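**Retrosynthetic overview**

1. The strategy rests on ring Y (C1–C2–C3–C4–C5–C9; C3 aroylated, C1 and C5 prenylated, C9 the bridging carbonyl), a dearomatised diprenyl aroylphloroglucinol whose C1 and C5 are spanned by C8(Me)(4-methylpent-3-enyl)–C7(prenyl, syn to the C2–C3–C4 bridge)–C6, with C8 on C1.
2. The C7 prenyl group is traced back to a C7 formyl group (two Wittig reactions), and the phenol to its TIPS ether.
3. Key disconnection: C5–C6 (alkylation of one prenylated ring carbon by a 2-(bromomethyl) enal) and C1–C8 (intramolecular Michael addition). Ring Y comes from the arene; ring X (C1–C8–C7–C6–C5–C9) is closed onto it in the same flask.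
4. Fragments: the diprenyl aroylphloroglucinol from phloroglucinol, 3-hydroxybenzoic acid and prenyl bromide; a geometrically pure bromo enal from methyl but-2-ynoate by syn-carbocupration and iodination. Its C=C geometry becomes C8.

Key step: step 8

Remark 1: the sense of induction of the cinchona phase-transfer salt in step 8 is assumed; the cinchoninium salt is written, and its pseudo-enantiomeric cinchonidinium salt is to be used if a first trial gives the antipode.
Remark 2: the leaving group is placed on C6 of an enal of fixed geometry, because a 3-acyloxy-2-methylene enal would create the C7=C8 bond only in the flask by E1cB, with no control of its geometry and therefore of C8.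
Remark 3: the phenol is masked as its TIPS ether before step 8, because a free phenoxide would compete as an O-nucleophile for the allylic bromide.

**Route**

Step 1
Reactants: 1 phloroglucinol; 2 3-hydroxybenzoic acid
Product: 3 (3-hydroxyphenyl)(2,4,6-trihydroxyphenyl)methanone
Conditions: Eaton's reagent (P2O5 in MeSO3H), 70 °C
Reagents that add atoms: none
Why: Friedel–Crafts C-acylation of the very electron-rich, threefold-symmetric arene by the activated acid should give the monoketone, since the acyl group deactivates the ring against a second acylation and the meta-hydroxy acid cannot close to a xanthone.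

Step 2
Reactants: 3 (3-hydroxyphenyl)(2,4,6-trihydroxyphenyl)methanone; 4 prenyl bromide (2.1 equiv)
Product: 5 (3-hydroxyphenyl)[2,4,6-trihydroxy-3,5-bis(3-methylbut-2-enyl)phenyl]methanone
Conditions: aq. KOH, 0 °C
Reagents that add atoms: none
Why: C-alkylation of the ambident acylphloroglucinol polyanion in water (the known double C-prenylation of 2,4,6-trihydroxybenzophenones) should occur at the two free ring carbons faster than O-alkylation of the hydrated 3′-phenoxide.

Step 3
Reactants: 5 (3-hydroxyphenyl)[2,4,6-trihydroxy-3,5-bis(3-methylbut-2-enyl)phenyl]methanone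
Product: 6 [2,4,6-trihydroxy-3,5-bis(3-methylbut-2-enyl)phenyl][3-(triisopropylsilyloxy)phenyl]methanone
Conditions: TIPSCl (1.05 equiv), imidazole, DMF, 0 °C
Reagents that add atoms: triisopropylsilyl chloride, CC(C)[Si](Cl)(C(C)C)C(C)C
Why: Silylation under steric control should take only the 3′-hydroxyl, because each phloroglucinol hydroxyl is flanked by two ortho substituents and two of them are hydrogen-bonded to the ketone.

Step 4
Reactants: 7 5-bromo-2-methylpent-2-ene; 8 methyl but-2-ynoate
Product: 11 methyl (2Z)-2-iodo-3,7-dimethylocta-2,6-dienoate (iodine cis to the 4-methylpent-3-enyl chain), via 4-methylpent-3-enylmagnesium bromide 9 (not isolated), via alkenylcopper 10 (not isolated)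
Conditions: Mg, THF; CuBr·SMe2, THF, −40 °C; 8, −78 °C; I2, −78 °C
Reagents that add atoms: iodine, II
Why: Syn-carbocupration of the alkynoate places the chain and copper cis, and iodinolysis of the alkenylcopper at −78 °C (before it can isomerise through the allenoate) should retain that geometry.

Step 5
Reactants: 11 methyl (2Z)-2-iodo-3,7-dimethylocta-2,6-dienoate
Product: 12 (2Z)-2-iodo-3,7-dimethylocta-2,6-dien-1-ol
Conditions: i-Bu2AlH (2.2 equiv), CH2Cl2, −78 °C
Reagents that add atoms: none
Why: Hydride reduction of the conjugated ester to the allylic alcohol leaves the alkenyl iodide and the alkene geometry untouched at low temperature.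

Step 6
Reactants: 12 (2Z)-2-iodo-3,7-dimethylocta-2,6-dien-1-ol
Product: 14 (2Z)-2-(hydroxymethyl)-3,7-dimethylocta-2,6-dienal (formyl cis to the 4-methylpent-3-enyl chain), via dilithio alkoxide 13 (not isolated)
Conditions: t-BuLi (3.1 equiv), Et2O, −78 °C; DMF, −78 to 0 °C; aq. NH4Cl
Reagents that add atoms: N,N-dimethylformamide, CN(C)C=O
Why: Iodine–lithium exchange on the lithium alkoxide gives a tetrasubstituted alkenyllithium that is configurationally stable at −78 °C, and its formylation with DMF proceeds with retention.

Step 7
Reactants: 14 (2Z)-2-(hydroxymethyl)-3,7-dimethylocta-2,6-dienal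
Product: 16 (2E)-2-(bromomethyl)-3,7-dimethylocta-2,6-dienal (CH2Br cis to the 3-methyl group; formyl cis to the chain), via allylic mesylate 15 (not isolated)
Conditions: MsCl, Et3N, CH2Cl2, −40 °C; LiBr, THF, 0 °C
Reagents that add atoms: lithium bromide, [Li+].[Br-]
Why: Mesylation and SN2 displacement by bromide at the primary allylic carbon should not touch the tetrasubstituted alkene, because the conjugated formyl group disfavours ionisation; the bromide is used at once.

Step 8
Reactants: 6 [2,4,6-trihydroxy-3,5-bis(3-methylbut-2-enyl)phenyl][3-(triisopropylsilyloxy)phenyl]methanone; 16 (2E)-2-(bromomethyl)-3,7-dimethylocta-2,6-dienal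
Product: 18 TIPS-protected bicyclo[3.3.1]nonane trione (4-enol) with the C7 formyl group endo (syn to the C2–C3–C4 bridge) and at C8 the methyl on the C9 side and the 4-methylpent-3-enyl group cis to the formyl group, via C5-alkylated dienone 17 (not isolated)
Conditions: CsOH·H2O (6 equiv), N-(9-anthracenylmethyl)-O-allylcinchoninium bromide (20 mol%), 4 Å molecular sieves, CH2Cl2, −50 °C; cold pH 6 phosphate buffer, used without chromatography
Reagents that add atoms: none
Why: Under solid–liquid phase-transfer conditions the dianion of 6, paired with the chiral ammonium ion, should be C-alkylated at one of its two prenyl-bearing carbons by SN2 displacement of the allylic bromide of 16 (C5–C6, dearomatising ring Y to dienone 17), and the remaining prenyl-bearing enolate carbon then adds to the fully substituted β-carbon of the tethered enal (C1–C8, intramolecular Michael addition); this is the alkylative dearomatisation–annulation known for diprenyl acylphloroglucinols and α-functionalised enals, including its phase-transfer enantioselective form. Ring X (C1–C8–C7–C6–C5–C9) closes 6-endo-trig (both enal carbons end up in the new ring) through a chair in which the enal lies over ring Y. C5 is set by the chiral ion pair in the alkylation, and C1 follows from it because the three-carbon bridge can only reach the ring face that carries C6. C8 is fixed by the enal geometry: in the chair the group cis to C6 (methyl) becomes axial on the C9 side and the group cis to the formyl (4-methylpent-3-enyl) equatorial, so the single geometry of 16 should give a single C8 configuration. C7 is set by protonation of the aldehyde enolate on its open exo face (the endo face is covered by the C2–C3–C4 bridge and the aroyl group), which leaves the formyl group endo. The step needs C- over O-alkylation and substitution at CH2Br instead of attack at the tetrasubstituted β-carbon, which the soft bromide, the delocalised dianion and the low temperature should secure, while the cold buffered work-up keeps the epimerisable C7 from equilibrating.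

Step 9
Reactants: 18 TIPS-protected C7-formyl trione
Product: 19 TIPS-protected C7-(2-methoxyvinyl) trione (E/Z mixture at the enol ether)
Conditions: Ph3PCH2OMe chloride (4 equiv), KN(SiMe3)2 (3.9 equiv), THF, −78 to 0 °C; pH 6 buffer
Reagents that add atoms: (methoxymethyl)triphenylphosphonium chloride, COC[P+](c1ccccc1)(c1ccccc1)c1ccccc1.[Cl-]
Why: Wittig olefination with excess ylide, whose first equivalent only turns the triketone into its inert potassium enolate (and undoes any reversible aldol closure of the endo formyl group onto C3), should add to the aldehyde at −78 °C faster than it deprotonates the hindered C7–H, so C7 is kept.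

Step 10
Reactants: 19 TIPS-protected C7-(2-methoxyvinyl) trione
Product: 20 TIPS-protected C7-(2-oxoethyl) trione
Conditions: 1 M HCl, THF, 0 °C to rt
Reagents that add atoms: water, O
Why: Acid hydrolysis of the enol ether is much faster than protonation of the trisubstituted prenyl alkenes, the aryl TIPS ether is stable to dilute acid, and C7 now carries CH2CHO and can no longer epimerise.

Step 11
Reactants: 20 TIPS-protected C7-(2-oxoethyl) trione
Product: 21 TIPS ether of the target
Conditions: i-PrPPh3 iodide (4 equiv), n-BuLi (3.9 equiv), THF, 0 °C; 20, −78 to 0 °C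
Reagents that add atoms: isopropyltriphenylphosphonium iodide, CC(C)[P+](c1ccccc1)(c1ccccc1)c1ccccc1.[I-]
Why: Wittig olefination with the non-stabilised isopropylidene ylide, again in excess so that the enol travels as its enolate, converts CH2CHO into the prenyl group without touching a stereocenter.

Step 12
Reactants: 21 TIPS ether of the target
Product: 22 CNP0406274.1, 4-hydroxy-3-(3-hydroxybenzoyl)-8-methyl-1,5,7-tris(3-methylbut-2-enyl)-8-(4-methylpent-3-enyl)bicyclo[3.3.1]non-3-ene-2,9-dione
Conditions: Bu4NF, AcOH (1:1), THF, 0 °C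
Reagents that add atoms: none
Why: Fluoride cleaves the aryl silyl ether under near-neutral buffered conditions, and nothing else in the molecule is fluoride-labile.

**Compound list**

1 | phloroglucinol | Oc1cc(O)cc(O)c1 | starting material
2 | 3-hydroxybenzoic acid | O=C(O)c1cccc(O)c1 | starting material
3 | (3-hydroxyphenyl)(2,4,6-trihydroxyphenyl)methanone | O=C(c1cccc(O)c1)c1c(O)cc(O)cc1O | intermediate
4 | prenyl bromide | CC(C)=CCBr | starting material
5 | (3-hydroxyphenyl)[2,4,6-trihydroxy-3,5-bis(3-methylbut-2-enyl)phenyl]methanone | CC(C)=CCc1c(O)c(CC=C(C)C)c(O)c(C(=O)c2cccc(O)c2)c1O | intermediate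
6 | [2,4,6-trihydroxy-3,5-bis(3-methylbut-2-enyl)phenyl][3-(triisopropylsilyloxy)phenyl]methanone | CC(C)=CCc1c(O)c(CC=C(C)C)c(O)c(C(=O)c2cccc(O[Si](C(C)C)(C(C)C)C(C)C)c2)c1O | intermediate
7 | 5-bromo-2-methylpent-2-ene | CC(C)=CCCBr | starting material
8 | methyl but-2-ynoate | CC#CC(=O)OC | starting material
9 | 4-methylpent-3-enylmagnesium bromide | CC(C)=CCC[Mg]Br | intermediate
10 | alkenylcopper (methyl 2-cuprio-3,7-dimethylocta-2,6-dienoate, copper cis to the chain) | COC(=O)/C([Cu])=C(C)/CCC=C(C)C | intermediate
11 | methyl (2Z)-2-iodo-3,7-dimethylocta-2,6-dienoate | COC(=O)/C(I)=C(C)/CCC=C(C)C | intermediate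
12 | (2Z)-2-iodo-3,7-dimethylocta-2,6-dien-1-ol | OC/C(I)=C(C)/CCC=C(C)C | intermediate
13 | dilithio alkoxide (lithium alkoxide and alkenyllithium of 12) | [Li]OC/C([Li])=C(C)/CCC=C(C)C | intermediate
14 | (2Z)-2-(hydroxymethyl)-3,7-dimethylocta-2,6-dienal | OC/C(C=O)=C(C)/CCC=C(C)C | intermediate
15 | (2Z)-2-formyl-3,7-dimethylocta-2,6-dienyl methanesulfonate | CS(=O)(=O)OC/C(C=O)=C(C)/CCC=C(C)C | intermediate
16 | (2E)-2-(bromomethyl)-3,7-dimethylocta-2,6-dienal | BrC/C(C=O)=C(C)/CCC=C(C)C | intermediate
17 | C5-alkylated cyclohexadienone (ring Y dearomatised, one quaternary carbon bearing prenyl and the enal side chain) | CC(C)=CCC/C(C)=C(C=O)/C[C@]1(CC=C(C)C)C(=O)C(CC=C(C)C)=C(O)C(C(=O)c2cccc(O[Si](C(C)C)(C(C)C)C(C)C)c2)=C1O | intermediate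
18 | TIPS-protected 7-formyl-4-hydroxy-8-methyl-1,5-bis(3-methylbut-2-enyl)-8-(4-methylpent-3-enyl)-3-aroylbicyclo[3.3.1]non-3-ene-2,9-dione, formyl endo | CC(C)=CCC[C@@]1(C)[C@@H](C=O)C[C@]2(CC=C(C)C)C(=O)[C@@]1(CC=C(C)C)C(=O)C(C(=O)c1cccc(O[Si](C(C)C)(C(C)C)C(C)C)c1)=C2O | intermediate
19 | TIPS-protected 7-(2-methoxyvinyl) analogue of 18 (E/Z mixture, enol ether geometry left open) | CC(C)=CCC[C@@]1(C)[C@@H](C=COC)C[C@]2(CC=C(C)C)C(=O)[C@@]1(CC=C(C)C)C(=O)C(C(=O)c1cccc(O[Si](C(C)C)(C(C)C)C(C)C)c1)=C2O | intermediate
20 | TIPS-protected 7-(2-oxoethyl) analogue of 18 | CC(C)=CCC[C@@]1(C)[C@@H](CC=O)C[C@]2(CC=C(C)C)C(=O)[C@@]1(CC=C(C)C)C(=O)C(C(=O)c1cccc(O[Si](C(C)C)(C(C)C)C(C)C)c1)=C2O | intermediate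
21 | TIPS ether of the target | CC(C)=CCC[C@@]1(C)[C@@H](CC=C(C)C)C[C@]2(CC=C(C)C)C(=O)[C@@]1(CC=C(C)C)C(=O)C(C(=O)c1cccc(O[Si](C(C)C)(C(C)C)C(C)C)c1)=C2O | intermediate
22 | CNP0406274.1 | CC(C)=CCC[C@@]1(C)[C@@H](CC=C(C)C)C[C@]2(CC=C(C)C)C(=O)[C@@]1(CC=C(C)C)C(=O)C(C(=O)c1cccc(O)c1)=C2O | target

Total step count: 12
Longest linear sequence: 9 steps (steps 4–12)

**Steps most likely to fail**

1. Step 8. The bimolecular alkylation may go partly at oxygen, or discriminate poorly between the two enantiotopic faces of the reacting ring carbon, or stall before the quaternary–quaternary closure. Fallback, setting out from 6 and returning at 18: form the first bond by conjugate addition–elimination instead of substitution.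
   - Commercial 2-bromo-3,3-diethoxyprop-1-ene is lithiated with t-BuLi to 3,3-diethoxy-2-lithioprop-1-ene F1.
   - F1 is added to commercial 6-methylhept-5-en-2-one to give 2-(diethoxymethyl)-3,7-dimethylocta-1,6-dien-3-ol F2.
   - Acetylation (Ac2O, DMAP, Et3N) gives the tertiary acetate F3.
   - Acetal hydrolysis (aqueous oxalic acid on silica) gives racemic 3-acetoxy-3,7-dimethyl-2-methyleneoct-6-enal F4.
   - With 6 under the phase-transfer conditions of step 8, the dianion adds to the methylene carbon of F4, acetate leaves by E1cB and the Michael closure follows; this pathway is C-selective by nature.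
   - Its price is that the elimination gives dienone 17 together with its enal geometric isomer F5, so that 18 is formed together with its C8 epimer F6, which has to be removed by chromatography.

2. Step 9. The basic ylide may deprotonate C7 faster than it adds to the hindered carbonyl, equilibrating the formyl group to the exo position. Fallback, setting out from 18 and returning at 20: a non-basic homologation.
   - Methylenation with Zn, CH2Br2 and TiCl4 gives the C7-vinyl compound F7.
   - Anti-Markovnikov hydroboration of the only monosubstituted alkene ([Ir(cod)Cl]2, dppe, pinacolborane) gives the pinacol boronate F8.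
   - Oxidation with NaBO3·4H2O gives the primary alcohol F9.
   - SO3·pyridine, DMSO, i-Pr2NEt oxidises F9 to 20.

3. Step 4. The α-cuprio ester may isomerise through its allenoate before iodinolysis, eroding the alkene geometry that later becomes C8. Fallback, setting out from 9 and returning at 14: a carbometalation whose alkenyl–metal bond is not conjugated to a carbonyl group.
   - Fe(acac)3-catalysed, alkoxide-directed syn-carbomagnesiation of commercial but-2-yn-1-ol with 9 delivers the chain to the alkyne carbon remote from oxygen and gives the alkenylmagnesium alkoxide F10.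
   - F10 is formylated in the same flask with DMF to give 14 directly, which replaces steps 4–6.

**Further compounds**

F1 | step 8 | 3,3-diethoxy-2-lithioprop-1-ene | [Li]C(=C)C(OCC)OCC
F2 | step 8 | 2-(diethoxymethyl)-3,7-dimethylocta-1,6-dien-3-ol | CCOC(OCC)C(=C)C(C)(O)CCC=C(C)C
F3 | step 8 | 3-(diethoxymethyl)-2,6-dimethyl... tertiary acetate of F2 | CCOC(OCC)C(=C)C(C)(OC(C)=O)CCC=C(C)C
F4 | step 8 | 3-acetoxy-3,7-dimethyl-2-methyleneoct-6-enal (racemic) | O=CC(=C)C(C)(OC(C)=O)CCC=C(C)C
F5 | step 8 | enal geometric isomer of dienone 17 | CC(C)=CCC/C(C)=C(C=O)\C[C@]1(CC=C(C)C)C(=O)C(CC=C(C)C)=C(O)C(C(=O)c2cccc(O[Si](C(C)C)(C(C)C)C(C)C)c2)=C1O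
F6 | step 8 | C8 epimer of 18 | CC(C)=CCC[C@]1(C)[C@@H](C=O)C[C@]2(CC=C(C)C)C(=O)[C@@]1(CC=C(C)C)C(=O)C(C(=O)c1cccc(O[Si](C(C)C)(C(C)C)C(C)C)c1)=C2O
F7 | step 9 | TIPS-protected C7-vinyl trione | CC(C)=CCC[C@@]1(C)[C@@H](C=C)C[C@]2(CC=C(C)C)C(=O)[C@@]1(CC=C(C)C)C(=O)C(C(=O)c1cccc(O[Si](C(C)C)(C(C)C)C(C)C)c1)=C2O
F8 | step 9 | TIPS-protected C7-[2-(pinacolboryl)ethyl] trione | CC(C)=CCC[C@@]1(C)[C@@H](CCB3OC(C)(C)C(C)(C)O3)C[C@]2(CC=C(C)C)C(=O)[C@@]1(CC=C(C)C)C(=O)C(C(=O)c1cccc(O[Si](C(C)C)(C(C)C)C(C)C)c1)=C2O
F9 | step 9 | TIPS-protected C7-(2-hydroxyethyl) trione | CC(C)=CCC[C@@]1(C)[C@@H](CCO)C[C@]2(CC=C(C)C)C(=O)[C@@]1(CC=C(C)C)C(=O)C(C(=O)c1cccc(O[Si](C(C)C)(C(C)C)C(C)C)c1)=C2O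
F10 | step 4 | alkenylmagnesium alkoxide from but-2-yn-1-ol and 9 (magnesium cis to the chain) | Br[Mg]OC/C([Mg]Br)=C(C)/CCC=C(C)C
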